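At early times the readings leave a gap between substrate and target. In the blue run, after 1.00 min, substrate reads 55% and target 1%, so 44.0% of the charge stands in forms that neither reading counts. In the grey run, through the middle of the course, the share counted by neither reading is 49.0% at 2.50 min and 34.0% at 15.0 min, while target climbs. Towards the end of that run substrate reads 2% and target still gains, from 60% to 64%. What is about to matter is that these readings count target free or not, whereas the question concerns free target.

| flask | substrate | reagent | free catalyst | second catalyst | remark | time |
|---|---|---|---|---|---|---|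
| blue | 0.061 M | 1.2 equiv | 1.1 mol% | 0.2 mol% | run made earlier |  |
| grey | 0.29 M | 1.2 equiv | 1.1 mol% | 0.2 mol% | run made earlier |  |
| Friday's | 0.050 M | 1.20 equiv | 1.1 mol% | 0.2 mol% |  | 20 min |
| Tuesday's | 0.10 M | 1.20 equiv | 1.1 mol% | 0.2 mol% |  | 20 min |
| Sunday's | 0.20 M | 1.20 equiv | 1.1 mol% | 0.2 mol% |  | 20 min |

| run | time / min | target / % | substrate / % |
|---|---|---|---|
| blue | 1.00 | 1 | 55 |
| blue | 2.00 | 3 | 43 |
| blue | 3.00 | 5 | 38 |
| blue | 5.00 | 10 | 35 |
| blue | 8.00 | 13 | 23 |
| blue | 15.0 | 25 | 17 |
| grey | 2.50 | 29 | 22 |
| grey | 5.00 | 42 | 15 |
| grey | 8.00 | 52 | 4 |
| grey | 10.0 | 55 | 6 |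
| grey | 12.0 | 60 | 8 |
| grey | 15.0 | 64 | 2 |

(each reading ± 2 percentage points)

- a reading or a percentage of target counts all its forms, free or not
- the concentration of target that is asked is that of its free form alone
- "hardly changes" means that all values lie within two and a half points (for a concentration: within two and a half percent of the largest)

* [target] (only what is free in solution) at the end for Friday's, Tuesday's, Sunday's, in this order
* the course of these numbers from the first flask to the last (falls all the way / falls, then rises / rises all the way / rises, then falls / hardly changes)

The zero of the scale is a first-order flask, in which the percent of target at a given time does not depend on the charge. Here it does. The odds of target, meaning its share divided by the rest of the charge, read 0.333 in the blue run and 1.78 in the grey run at the same time. That is a factor of 5.35 for a factor of 4.75 in charge, which is close to overall second order. So the odds are divided by charge and time: blue gives 0.364 M⁻¹ min⁻¹, grey gives 0.409 M⁻¹ min⁻¹, and their mean is the odds rate g, the odds of target gained per unit of charge and time, 0.386 M⁻¹ min⁻¹, itself a reading.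

Carried to 20 min, g gives target in every form of 0.0139 M for Friday's, 0.0436 M for Tuesday's and 0.121 M for Sunday's. This reckoning commits to these totals and names no free value beneath them. The forecast does name one, 0.013 M, 0.042 M and 0.115 M, course rises all the way, holding that “free target is only slightly below total”. The flasks give 0.00561 M, 0.00564 M and 0.00565 M, so the course hardly changes.

    substrate + free catalyst ⇌ free catalyst + open intermediate (K = 2.30, k = 1500 M⁻¹ min⁻¹)
    second catalyst + open intermediate ⇌ catalyst intermediate (K = 26.0 M⁻¹, k = 2000 M⁻¹ min⁻¹)
    reagent + catalyst intermediate → second catalyst + target (k = 370 M⁻¹ min⁻¹)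
    2 free catalyst ⇌ resting dimer (K = 1.80 × 10⁵ M⁻¹, k = 1500 M⁻¹ min⁻¹)
    substrate + reagent → uncatalysed product (k = 0.760 M⁻¹ min⁻¹)
    crystals ⇌ target, rate k6*(cs6 - [target]) while solid is left; crystals form when [target] > cs6 (solubility = 5.60 mM, k = 28.0 min⁻¹)

Crystals exchange with dissolved target with a half-time of 0.0248 min, far shorter than the 20 min of the run. At 20.0 min in Friday's, dissolved target is made and used up, its going into other forms counted as use, at a ratio of 0.999, with free target at 0.00561 M against a solubility of 5.6 mM. For Sunday's g gives 60.7% of the charge, and target in every form stands at 61.2%, of which crystals are 58.4%. For Friday's g gives 27.9%, and target in every form stands at 21.3%, of which crystals are 10.1%.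

Readings and results come from a simulation for an exercise.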